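**Assumptions (one line each)**
- The SMILES encodes the C2-symmetric (R,R)-isomer, not the meso form: at each benzylic carbon the CIP order is syncarpyl > aryl > isopropyl > H, and both centres come out R. Enolised triones are drawn as in the target.
- The facial sense of the chiral diene in Step 7 is not predictable with certainty for this new acceptor class. It is checked on the mono-arylidene from 2,4,6-tris(benzyloxy)benzaldehyde, and the antipodal ligand is used if needed; nothing else changes.

**Retrosynthetic overview**
1. Target 15 ⇒ tri-O-benzyl bis-isopropenyl compound 14; one neutral H2/Pd step removes the benzyl groups and converts isopropenyl to isopropyl.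
2. 14 ⇒ bis(arylidene-syncarpic) acceptor 12 by cutting the CH–C(isopropenyl) bond at both stereocentres (double Rh/chiral-diene conjugate alkenylation). This replaces the usual Ar–CH Friedel–Crafts/Michael disconnection.
3. 12 ⇒ dialdehyde 7 + 2 × syncarpic acid 11 (double Knoevenagel).
4. 7 ⇒ phloroglucinol (acylation, double Vilsmeier, benzylation); 11 ⇒ phloroacetophenone (dearomative tetramethylation, deacetylation).
5. Ring order: no ring is built de novo. The cyclohexanetrione rings are made first by dearomatisation, then attached to the benzene ring carried through from phloroglucinol.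

**Route**

Step 1
Reactants: 1 phloroglucinol; 2 hexanoyl chloride
Product: 3, 1-(2,4,6-trihydroxyphenyl)hexan-1-one
Conditions: AlCl3 (4 equiv), PhNO2/CH2Cl2, 0 → 40 °C; then 1 M HCl
Reagents that add atoms: hexanoyl chloride, CCCCCC(=O)Cl
Why: Friedel–Crafts C-acylation of the symmetric, highly activated arene stops at mono-acylation because the chelated acyl group deactivates the ring.

Step 2
Reactants: 3; 4 N,N-dimethylformamide
Product: 5, 5-hexanoyl-2,4,6-trihydroxybenzene-1,3-dicarbaldehyde
Conditions: POCl3 (5 equiv), DMF (6 equiv), EtOAc, 0 °C → rt; then H2O, 60 °C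
Reagents that add atoms: DMF, CN(C)C=O (formyl C–H); water, O (formyl oxygen)
Why: Vilsmeier–Haack formylation at the two equivalent free positions, each ortho/para to three OH groups, followed by iminium hydrolysis; this is the known way to make diformyl-acylphloroglucinols.

Step 3
Reactants: 5; 6 benzyl bromide
Product: 7, 2,4,6-tris(benzyloxy)-5-hexanoylbenzene-1,3-dicarbaldehyde
Conditions: BnBr (4.5 equiv), Cs2CO3, TBAI (cat.), DMF, 60 °C
Reagents that add atoms: benzyl bromide, BrCc1ccccc1
Why: Williamson O-alkylation of carboxylate-like (vinylogous acid) phenoxides with no ring C–H left for C-benzylation; benzyl is chosen because it blocks hemiketal and o-quinone-methide chemistry later and comes off under neutral H2.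

Step 4
Reactants: 8, 1-(2,4,6-trihydroxyphenyl)ethan-1-one (phloroacetophenone); 9 iodomethane
Product: 10, 2-acetyl-3-hydroxy-4,4,6,6-tetramethylcyclohex-2-ene-1,5-dione (acetylsyncarpic acid)
Conditions: NaOMe (5.5 equiv), MeI (8 equiv), MeOH, 0 °C → reflux
Reagents that add atoms: iodomethane, CI
Why: exhaustive dearomative C-methylation of the phloroglucinol polyanion, twice at each of the two unsubstituted ring carbons (known route to the syncarpic skeleton).

Step 5
Reactants: 10
Product: 11, syncarpic acid (5-hydroxy-2,2,6,6-tetramethylcyclohex-4-ene-1,3-dione)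
Conditions: 6 M aq. HCl, reflux
Reagents that add atoms: none
Why: acid-mediated retro-Claisen deacetylation of the β-triketone; the gem-dimethyl groups prevent rearomatisation.

Step 6
Reactants: 7; 11 (2.2 equiv)
Product: 12, 2,2'-{[2,4,6-tris(benzyloxy)-5-hexanoyl-1,3-phenylene]dimethanylylidene}bis(4,4,6,6-tetramethylcyclohexane-1,3,5-trione)
Conditions: piperidine (20 mol %), AcOH (20 mol %), toluene, 4 Å MS, 60 °C
Reagents that add atoms: syncarpic acid, CC1(C)C(=O)C=C(O)C(C)(C)C1=O
Why: double Knoevenagel condensation at the two aldehydes (the di-ortho-substituted aryl ketone is inert); the symmetric dione gives no E/Z isomers, and the flanking OBn groups disfavour addition of a second syncarpic acid.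

Step 7
Reactants: 12; 13, 2-isopropenyl-4,4,5,5-tetramethyl-1,3,2-dioxaborolane (4 equiv)
Product: 14, 1-{2,4,6-tris(benzyloxy)-3,5-bis[(1R)-1-(2-hydroxy-3,3,5,5-tetramethyl-4,6-dioxocyclohex-1-en-1-yl)-2-methylprop-2-en-1-yl]phenyl}hexan-1-one
Conditions: [RhCl(C2H4)2]2 (5 mol %), (R,R)-Ph-bod* (11 mol %), K3PO4 (2.5 equiv), dioxane/H2O 10:1, 40 °C; then aq. KHSO4; chromatography to remove the meso isomer
Reagents that add atoms: isopropenyl-Bpin, C=C(C)B1OC(C)(C)C(C)(C)O1
Why: Proposed new method: two-fold Rh(I)/chiral-diene Hayashi–Miyaura-type 1,4-alkenylation of an arylidene cyclic 1,3-dione (closest known type: Rh/diene additions of aryl- and alkenylboron reagents to arylidene malonate/Meldrum's-acid-type acceptors), in which isopropenyl–Rh carbometalates each exocyclic C=C with the diene distinguishing the Ar/H enantiofaces, the Rh oxa-π-allyl is hydrolysed to the enol, the boronate has no uncatalysed background, and independent catalyst control at both sites diverts the minor sense into the separable meso diastereomer (Horeau amplification) to give (R,R)-14, whose centres cannot scramble by o-quinone-methide retro-Michael because the phenols are benzylated.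

Step 8
Reactants: 14
Product: 15, (R,R)-myrtucommulone F, 1-{2,4,6-trihydroxy-3,5-bis[(1R)-1-(2-hydroxy-3,3,5,5-tetramethyl-4,6-dioxocyclohex-1-en-1-yl)-2-methylpropyl]phenyl}hexan-1-one
Conditions: H2 (1 atm), 10% Pd/C, EtOAc, rt; neutral filtration, no acid or base in work-up
Reagents that add atoms: none
Why: one neutral heterogeneous hydrogenation cleaves the three aryl benzyl ethers and saturates the two 1,1-disubstituted alkenes without creating or touching a stereocentre, while the chelated aryl ketone and tetrasubstituted enol C=C are inert and acid-induced cyclodehydration or base-induced retro-Michael is avoided.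

**Compound list**
1 | phloroglucinol | Oc1cc(O)cc(O)c1 | starting material
2 | hexanoyl chloride | CCCCCC(=O)Cl | starting material
3 | 1-(2,4,6-trihydroxyphenyl)hexan-1-one | CCCCCC(=O)c1c(O)cc(O)cc1O | intermediate
4 | N,N-dimethylformamide | CN(C)C=O | starting material (reagent)
5 | 5-hexanoyl-2,4,6-trihydroxybenzene-1,3-dicarbaldehyde | CCCCCC(=O)c1c(O)c(C=O)c(O)c(C=O)c1O | intermediate
6 | benzyl bromide | BrCc1ccccc1 | starting material
7 | 2,4,6-tris(benzyloxy)-5-hexanoylbenzene-1,3-dicarbaldehyde | CCCCCC(=O)c1c(OCc2ccccc2)c(C=O)c(OCc2ccccc2)c(C=O)c1OCc1ccccc1 | intermediate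
8 | 1-(2,4,6-trihydroxyphenyl)ethan-1-one | CC(=O)c1c(O)cc(O)cc1O | starting material
9 | iodomethane | CI | starting material
10 | 2-acetyl-3-hydroxy-4,4,6,6-tetramethylcyclohex-2-ene-1,5-dione | CC(=O)C1=C(O)C(C)(C)C(=O)C(C)(C)C1=O | intermediate
11 | syncarpic acid | CC1(C)C(=O)C=C(O)C(C)(C)C1=O | intermediate
12 | bis(arylidene-syncarpic) acceptor | CCCCCC(=O)c1c(OCc2ccccc2)c(C=C2C(=O)C(C)(C)C(=O)C(C)(C)C2=O)c(OCc2ccccc2)c(C=C2C(=O)C(C)(C)C(=O)C(C)(C)C2=O)c1OCc1ccccc1 | intermediate
13 | 2-isopropenyl-4,4,5,5-tetramethyl-1,3,2-dioxaborolane | C=C(C)B1OC(C)(C)C(C)(C)O1 | starting material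
14 | (R,R)-tri-O-benzyl bis-isopropenyl adduct | CCCCCC(=O)c1c(OCc2ccccc2)c([C@H](C2=C(O)C(C)(C)C(=O)C(C)(C)C2=O)C(C)=C)c(OCc2ccccc2)c([C@H](C2=C(O)C(C)(C)C(=O)C(C)(C)C2=O)C(C)=C)c1OCc1ccccc1 | intermediate
15 | (R,R)-myrtucommulone F | CCCCCC(=O)c1c(O)c([C@H](C2=C(O)C(C)(C)C(=O)C(C)(C)C2=O)C(C)C)c(O)c([C@H](C2=C(O)C(C)(C)C(=O)C(C)(C)C2=O)C(C)C)c1O | target

**Step count**
- Total: 8 steps.
- Longest linear sequence: 6 steps (1 → 3 → 5 → 7 → 12 → 14 → 15; Steps 1, 2, 3, 6, 7, 8).

**Three steps most likely to fail, with fallbacks**
1. Step 7 (double asymmetric alkenylation). The di-ortho-substituted arylidene may react slowly or with poor selectivity, and aqueous base may cause retro-Knoevenagel. Fallback: reverse the polarity at the same carbon. Convert 3 with isobutyraldehyde and p-TolSO2H into the bis(1-tosyl-2-methylpropyl) derivative, generate the o-quinone methides in situ, and add syncarpic acid 11 under a chiral bifunctional squaramide catalyst, so the CH–syncarpyl bond is the stereodefining bond and no protecting groups are needed.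
2. Step 6 (double Knoevenagel on a hindered dialdehyde). Incomplete second condensation or bis-addition of syncarpic acid are the likely problems. Fallback: form the C=C by elimination instead of direct condensation. Isolate the bis-Mannich adduct of 7, piperidine and 11 (the zwitterion drives the equilibrium), then expel piperidine with acid in a separate step.
3. Step 3 (exhaustive O-benzylation of three chelated, strongly acidic phenols). Fallback: avoid phenol alkylation altogether. Start from commercial 1,3,5-tris(benzyloxy)benzene, acylate with hexanoic acid/TFAA, then introduce the two formyl groups by low-temperature Rieche formylation (Cl2CHOMe/SnCl4) to reach 7.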